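## Retrosynthetic overview

1. Target 28 ⇐ hydrogenation of α-methylene lactone 27 ⇐ allylzinc addition/lactonisation on the C3 aldehyde 23; the C13 methyl comes from alkylation of the fused α-hydroxy lactone.
2. Fused lactone ⇐ glyoxylate aldol at C12 plus C11 reduction of cyclopentanone 13 ⇐ diazoalkane expansion (inserting C10 with its ethyl group) of dichlorocyclobutanone 11.
3. Key step: 11 ⇐ [2+2] cycloaddition of dichloroketene to the bicyclic ene-lactam 8, which sets C9a and C9 from C3.
4. 8 ⇐ intramolecular Wittig closure of N-(5-bromopentanoyl) lactam 5 ⇐ (S)-pyroglutaminol 1, the only source of chirality.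
5. Ring order: pyrrolidine (bought) → azepine → four-membered ring → cyclopentane → fused lactone → side-chain lactone.

Atom labels used below: pyrrolidine N4–C3–C2–C1–C9a; azepane C5–C9; cyclopentane C9a–C9–C10(Et)–C11(O)–C12; fused lactone C13 (C–OH, Me) and C14 (C=O); side-chain lactone C18 (CH–O), C19, C20 (CH–Me), C21 (C=O). The target is (3S,9R,9aR,10R,11R,12S,13S,18S,20S).

Assumption: freshly prepared reagents (1-diazopropane in Et2O from N-nitroso-N-propylurea/KOH; LiN(iPr)2) count as reagents, not as starting materials.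

## Route

Step 1
Reactants: 1 (S)-5-(hydroxymethyl)pyrrolidin-2-one
Product: 2 (S)-5-({[tert-butyl(dimethyl)silyl]oxy}methyl)pyrrolidin-2-one
Conditions: TBSCl, imidazole, DMF, rt
Reagents that add atoms: tert-butyldimethylsilyl chloride, CC(C)(C)[Si](C)(C)Cl
Why: Silylation of the primary alcohol gives a base-stable ether that carries C3 and its future C18 carbon through all enolate steps.

Step 2
Reactants: 2 (S)-5-({[tert-butyl(dimethyl)silyl]oxy}methyl)pyrrolidin-2-one; 3 5-bromopentanoyl chloride
Product: 5 (S)-1-(5-bromopentanoyl)-5-({[tert-butyl(dimethyl)silyl]oxy}methyl)pyrrolidin-2-one, via lithium lactamate 4 (not isolated)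
Conditions: n-BuLi, THF, −78 °C; then 3, −78 → 0 °C
Reagents that add atoms: 5-bromopentanoyl chloride (3), ClC(=O)CCCCBr
Why: N-acylation of the lithiated lactam installs C5–C9 and turns the ring carbonyl (future C9a) into an electrophilic imide carbonyl.

Step 3
Reactants: 5 (S)-1-(5-bromopentanoyl)-5-({[tert-butyl(dimethyl)silyl]oxy}methyl)pyrrolidin-2-one
Product: 8 (3S)-3-({[tert-butyl(dimethyl)silyl]oxy}methyl)-1,2,3,6,7,8-hexahydro-5H-pyrrolo[1,2-a]azepin-5-one (C9=C9a ene-lactam), via phosphonium bromide 6 (not isolated), via phosphorus ylide 7 (not isolated)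
Conditions: PPh3, MeCN, 80 °C; evaporate; then KN(SiMe3)2, toluene (0.01 M), 0 → 110 °C
Reagents that add atoms: none
Why: Intramolecular Wittig olefination of the imide ring carbonyl by the tethered ylide closes the seven-membered ring and gives the enamide needed for the cycloaddition.

Step 4
Reactants: 8 ene-lactam; 9 dichloroacetyl chloride
Product: 11 tricyclic 2,2-dichlorocyclobutanone, cis-fused across C9–C9a (C=O carbon C11 on C9, CCl2 carbon C12 on C9a, N4 and C8 on the same face, C12 trans to the CH2OTBS group), via dichloroketene 10 (not isolated)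
Conditions: 9 (slow addition), Et3N, hexane, 40 °C
Reagents that add atoms: dichloroacetyl chloride (9), ClC(Cl)C(Cl)=O, delivered as dichloroketene (10), ClC(Cl)=C=O
Why: Ketene–alkene [2+2] cycloaddition; the ketene carbonyl carbon bonds to the nucleophilic enamide carbon C9 and CCl2 to C9a, suprafacially on the face opposite the pseudoaxial CH2OTBS group, so C9a (quaternary) and C9 are set from C3.

Step 5
Reactants: 11 tricyclic dichlorocyclobutanone
Product: 12 2,2-dichloro-5-ethylcyclopentanone analogue of 11 (C12 = CCl2, C11 = C=O, C10 = CH–Et, mixture of C10 epimers)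
Conditions: 1-diazopropane (Et2O solution), MeOH (cat.), Et2O, 0 °C → rt
Reagents that add atoms: 1-diazopropane, CCC=[N+]=[N-]
Why: Diazoalkane ring expansion (Büchner–Curtius–Schlotterbeck homologation) of the activated α,α-dichlorocyclobutanone; the non-chlorinated C9 migrates with retention, inserting C10 with its ethyl group between C11 and C9.

Step 6
Reactants: 12 dichloro ethyl cyclopentanone
Product: 13 cyclopentanone with C12 methylene, C11 ketone and C10 ethyl trans to C8 (10R); lactam and silyl ether intact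
Conditions: Zn dust, AcOH, 60 °C; then DBU (cat.), CH2Cl2, rt
Reagents that add atoms: none
Why: Zinc reductive dechlorination followed by base equilibration of the epimerisable C10 to the more stable trans-2,3-disubstituted cyclopentanone.

Step 7
Reactants: 13 cyclopentanone; 14 ethyl glyoxylate
Product: 16 β-hydroxy ketone carrying CH(OH)CO2Et on C12, cis to the C10 ethyl group (C13 epimers), via lithium enolate 15 (not isolated)
Conditions: LiN(iPr)2, THF, −78 °C; then 14, −78 °C; AcOH
Reagents that add atoms: ethyl glyoxylate (14), O=CC(=O)OCC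
Why: Kinetic deprotonation at the CH2 (C12) rather than the CH (C10), then aldol addition on the convex face away from the cis-fused azepinone, places C13 on the face of C1 and the ethyl group.

Step 8
Reactants: 16 β-hydroxy ketone
Product: 18 cis-fused α-hydroxy-γ-lactone (O on C11, C13H–OH, C14=O; C13 epimers) with lactam and silyl ether intact, via dilithium dialkoxide 17 (not isolated)
Conditions: LiBH(s-Bu)3 (2.2 equiv), THF, −78 °C → rt; then H2O
Reagents that add atoms: none
Why: The bulky hydride attacks the ketone opposite the two flanking cis substituents, giving the all-cis C11 alkoxide, which lactonises onto the ethyl ester.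

Step 9
Reactants: 18 hydroxy lactone lactam
Product: 19 hydroxy lactone tertiary amine (C5 now CH2)
Conditions: Zn(OAc)2 (10 mol %), (EtO)3SiH, THF, 40 °C; aq. KF work-up
Reagents that add atoms: none
Why: Zinc-catalysed hydrosilylation reduces the tertiary lactam selectively over the lactone and silyl ether; any transient O-silylation of the C13 hydroxyl is undone by the fluoride work-up.

Step 10
Reactants: 19 hydroxy lactone amine
Product: 21 (13S)-13-hydroxy-13-methyl lactone, target-configured at C9, C9a, C10, C11, C12 and C13, with CH2OTBS on C3, via dilithium dianion 20 (not isolated)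
Conditions: LiN(iPr)2 (2.3 equiv), THF, −78 → −40 °C; then MeI, −78 °C; AcOH
Reagents that add atoms: iodomethane, CI
Why: C-alkylation of the alkoxide–enolate dianion occurs on the convex face of the cis-fused bicycle, anti to quaternary C9a, so methyl ends exo and hydroxyl endo, and both C13 epimers of 19 converge.

Step 11
Reactants: 21 silyl ether
Product: 22 C3 hydroxymethyl compound
Conditions: HF·pyridine, THF, 0 °C → rt
Reagents that add atoms: none
Why: Fluoride desilylation frees the primary alcohol without touching the lactone or the tertiary alcohol.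

Step 12
Reactants: 22 primary alcohol
Product: 23 C3 aldehyde
Conditions: Dess–Martin periodinane, CH2Cl2, 0 °C → rt
Reagents that add atoms: none
Why: Dess–Martin oxidation stops at the aldehyde and leaves the tertiary alcohol untouched; the α-amino aldehyde is used crude to avoid C3 epimerisation.

Step 13
Reactants: 23 C3 aldehyde; 24 ethyl 2-(bromomethyl)acrylate
Product: 27 (18S)-α-methylene-γ-butyrolactone on C3, via allylzinc bromide 25 (not isolated), via zinc alkoxide 26 (not isolated)
Conditions: Zn dust, 24 (3 equiv), THF, 0 °C → rt; aq. NH4Cl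
Reagents that add atoms: ethyl 2-(bromomethyl)acrylate (24), C=C(CBr)C(=O)OCC
Why: Dreiding–Schmidt reaction (Barbier-type allylzinc addition then lactonisation); zinc bridging N4 and the aldehyde oxygen (Cram chelate) directs attack from the side of the C3 hydrogen to give the threo (18S) alkoxide, which closes onto the ester.

Step 14
Reactants: 27 α-methylene lactone
Product: 28 target, CNP0260919.3
Conditions: H2 (1 atm), 10% Pd/C, EtOAc, rt
Reagents that add atoms: none
Why: Heterogeneous hydrogenation delivers hydrogen to the exocyclic alkene from the face opposite the C18 substituent, giving the cis (20S) α-methyl lactone.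

## Compound list

1 | (S)-5-(hydroxymethyl)pyrrolidin-2-one | O=C1CC[C@@H](CO)N1 | starting material
2 | (S)-5-({[tert-butyl(dimethyl)silyl]oxy}methyl)pyrrolidin-2-one | O=C1CC[C@@H](CO[Si](C)(C)C(C)(C)C)N1 | intermediate
3 | 5-bromopentanoyl chloride | ClC(=O)CCCCBr | starting material
4 | lithium lactamate of 2 (N-lithio) | O=C1CC[C@@H](CO[Si](C)(C)C(C)(C)C)N1[Li] | intermediate
5 | (S)-1-(5-bromopentanoyl)-5-({[tert-butyl(dimethyl)silyl]oxy}methyl)pyrrolidin-2-one | O=C1CC[C@@H](CO[Si](C)(C)C(C)(C)C)N1C(=O)CCCCBr | intermediate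
6 | {5-[(S)-2-({[tert-butyl(dimethyl)silyl]oxy}methyl)-5-oxopyrrolidin-1-yl]-5-oxopentyl}triphenylphosphonium bromide | O=C1CC[C@@H](CO[Si](C)(C)C(C)(C)C)N1C(=O)CCCC[P+](c1ccccc1)(c1ccccc1)c1ccccc1.[Br-] | intermediate
7 | (S)-5-({[tert-butyl(dimethyl)silyl]oxy}methyl)-1-[5-(triphenylphosphoranylidene)pentanoyl]pyrrolidin-2-one | O=C1CC[C@@H](CO[Si](C)(C)C(C)(C)C)N1C(=O)CCCC=P(c1ccccc1)(c1ccccc1)c1ccccc1 | intermediate
8 | (3S)-3-({[tert-butyl(dimethyl)silyl]oxy}methyl)-1,2,3,6,7,8-hexahydro-5H-pyrrolo[1,2-a]azepin-5-one | O=C1CCCC=C2CC[C@@H](CO[Si](C)(C)C(C)(C)C)N12 | intermediate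
9 | dichloroacetyl chloride | ClC(Cl)C(Cl)=O | starting material
10 | dichloroketene | ClC(Cl)=C=O | intermediate
11 | tricyclic 2,2-dichlorocyclobutanone cis-fused across C9–C9a (C11=O on C9, C12Cl2 on C9a, C12 trans to CH2OTBS) | O=C1C(Cl)(Cl)[C@]23CC[C@@H](CO[Si](C)(C)C(C)(C)C)N2C(=O)CCC[C@H]13 | intermediate
12 | 2,2-dichloro-5-ethylcyclopentanone analogue (C10 epimers) | CCC1C(=O)C(Cl)(Cl)[C@]23CC[C@@H](CO[Si](C)(C)C(C)(C)C)N2C(=O)CCC[C@H]13 | intermediate
13 | (10R)-ethyl cyclopentanone lactam, ethyl trans to C8 | CC[C@H]1C(=O)C[C@]23CC[C@@H](CO[Si](C)(C)C(C)(C)C)N2C(=O)CCC[C@H]13 | intermediate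
14 | ethyl glyoxylate | O=CC(=O)OCC | starting material
15 | lithium enolate of 13 (C11–OLi, C11=C12) | CC[C@H]1C(O[Li])=C[C@]23CC[C@@H](CO[Si](C)(C)C(C)(C)C)N2C(=O)CCC[C@H]13 | intermediate
16 | aldol adduct: CH(OH)CO2Et on C12, cis to ethyl (C13 epimers) | CC[C@H]1C(=O)[C@@H](C(O)C(=O)OCC)[C@]23CC[C@@H](CO[Si](C)(C)C(C)(C)C)N2C(=O)CCC[C@H]13 | intermediate
17 | dilithium C11,C13-dialkoxide of the all-cis diol ester | CC[C@H]1[C@@H](O[Li])[C@@H](C(O[Li])C(=O)OCC)[C@]23CC[C@@H](CO[Si](C)(C)C(C)(C)C)N2C(=O)CCC[C@H]13 | intermediate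
18 | cis-fused α-hydroxy-γ-lactone, lactam (C13 epimers) | CC[C@H]1[C@H]2OC(=O)C(O)[C@H]2[C@]23CC[C@@H](CO[Si](C)(C)C(C)(C)C)N2C(=O)CCC[C@H]13 | intermediate
19 | cis-fused α-hydroxy-γ-lactone, tertiary amine (C13 epimers) | CC[C@H]1[C@H]2OC(=O)C(O)[C@H]2[C@]23CC[C@@H](CO[Si](C)(C)C(C)(C)C)N2CCCC[C@H]13 | intermediate
20 | dilithium alkoxide–enolate dianion of 19 | CC[C@H]1[C@H]2OC(O[Li])=C(O[Li])[C@H]2[C@]23CC[C@@H](CO[Si](C)(C)C(C)(C)C)N2CCCC[C@H]13 | intermediate
21 | (13S)-13-hydroxy-13-methyl lactone amine, CH2OTBS on C3 | CC[C@H]1[C@H]2OC(=O)[C@@](C)(O)[C@H]2[C@]23CC[C@@H](CO[Si](C)(C)C(C)(C)C)N2CCCC[C@H]13 | intermediate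
22 | C3 hydroxymethyl compound | CC[C@H]1[C@H]2OC(=O)[C@@](C)(O)[C@H]2[C@]23CC[C@@H](CO)N2CCCC[C@H]13 | intermediate
23 | C3 aldehyde | CC[C@H]1[C@H]2OC(=O)[C@@](C)(O)[C@H]2[C@]23CC[C@@H](C=O)N2CCCC[C@H]13 | intermediate
24 | ethyl 2-(bromomethyl)acrylate | C=C(CBr)C(=O)OCC | starting material
25 | [2-(ethoxycarbonyl)prop-2-en-1-yl]zinc bromide | C=C(C[Zn]Br)C(=O)OCC | intermediate
26 | zinc alkoxide of the (18S) hydroxy ester | CC[C@H]1[C@H]2OC(=O)[C@@](C)(O)[C@H]2[C@]23CC[C@@H]([C@@H](O[Zn]Br)CC(=C)C(=O)OCC)N2CCCC[C@H]13 | intermediate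
27 | (18S)-α-methylene-γ-butyrolactone | CC[C@H]1[C@H]2OC(=O)[C@@](C)(O)[C@H]2[C@]23CC[C@@H]([C@@H]4CC(=C)C(=O)O4)N2CCCC[C@H]13 | intermediate
28 | CNP0260919.3, (3S,9R,9aR,10R,11R,12S,13S,18S,20S) | CC[C@H]1[C@H]2OC(=O)[C@@](C)(O)[C@H]2[C@]23CC[C@@H]([C@@H]4C[C@H](C)C(=O)O4)N2CCCC[C@H]13 | target

## Step count and risks

Total step count: 14. Longest linear sequence: 14 (fully linear from 1).

Most likely to fail:

Step 3 (Wittig closure of a seven-membered ring on an imide carbonyl; the ylide may instead acylate and open the imide). Fallback: set out from 2 and acylate its lithium salt with hex-5-enoyl chloride to give (S)-5-({[tert-butyl(dimethyl)silyl]oxy}methyl)-1-(hex-5-enoyl)pyrrolidin-2-one F1. Close the ring by titanium-alkylidene carbonyl–olefin metathesis (TiCl4, Zn, PbCl2, TMEDA, CH3CHBr2, THF, 65 °C), which joins the internal alkene carbon to the ring carbonyl carbon and comes back to the route at ene-lactam 8.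

Step 7 (regio- and face-selectivity of the kinetic enolate, and possible β-elimination of the amide nitrogen from the C12 enolate). Fallback: set out from dichloro ketone 12. SmI2 (2.2 equiv, THF, −78 °C) cleaves one C–Cl bond to give the samarium enolate regiospecifically at C12, which is trapped by ethyl glyoxylate 14 to give the α-chloro aldol F2. Radical dechlorination (Bu3SnH, AIBN, benzene, 80 °C) and DBU equilibration of C10 and C12 then come back to the route at 16.

Step 13 (the threo outcome needs chelation by the hindered N4; Felkin–Anh addition would give the 18R epimer). Fallback: set out from silyl ether 21. Jones reagent (CrO3, H2SO4, acetone) cleaves the silyl ether and oxidises to the C3 carboxylic acid F3. POCl3 in DMF decarbonylates it to the bicyclic C3 iminium chloride F4, which is trapped in situ by 3-methyl-2-(triisopropylsilyloxy)furan F5 (from 3-methylfuran-2(5H)-one, TIPSOTf, Et3N) in a threo-selective vinylogous Mannich reaction to give butenolide F6. Hydrogenation (H2, Pd/C) comes back to the route at the target 28. This fallback re-creates C3 under control of the C9a substituents, so its facial selectivity would have to be checked.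

Further compounds

F1 | step 3 | (S)-5-({[tert-butyl(dimethyl)silyl]oxy}methyl)-1-(hex-5-enoyl)pyrrolidin-2-one | O=C1CC[C@@H](CO[Si](C)(C)C(C)(C)C)N1C(=O)CCCC=C
F2 | step 7 | α-chloro aldol: C12 bears Cl and CH(OH)CO2Et (C10, C12, C13 epimers) | CCC1C(=O)C(Cl)(C(O)C(=O)OCC)[C@]23CC[C@@H](CO[Si](C)(C)C(C)(C)C)N2C(=O)CCC[C@H]13
F3 | step 13 | C3 carboxylic acid of the tricyclic hydroxy lactone amine | CC[C@H]1[C@H]2OC(=O)[C@@](C)(O)[C@H]2[C@]23CC[C@@H](C(=O)O)N2CCCC[C@H]13
F4 | step 13 | bicyclic C3=N4 iminium chloride | CC[C@H]1[C@H]2OC(=O)[C@@](C)(O)[C@H]2[C@]23CCC=[N+]2CCCC[C@H]13.[Cl-]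
F5 | step 13 | 3-methyl-2-(triisopropylsilyloxy)furan | Cc1ccoc1O[Si](C(C)C)(C(C)C)C(C)C
F6 | step 13 | (18S)-3-methylbutenolide on C3 | CC[C@H]1[C@H]2OC(=O)[C@@](C)(O)[C@H]2[C@]23CC[C@@H]([C@@H]4C=C(C)C(=O)O4)N2CCCC[C@H]13
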